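## Retrosynthetic overview

- (−)-Carinol ⇐ diethyl 2-hydroxy-2,3-bis(arylmethyl)butanedioate, by reduction of both esters to the two CH2OH groups.
- That diester ⇐ an α-hydroxy aryl ketone, by hydrogenolysis of the benzylic C=O to CH2 (the same operation removes the one benzyl ether).
- Key disconnection, ArC(=O)–C(OH): O-benzylvanillin is added as an acyl anion (Breslow intermediate of a chiral triazolylidene) to the ketone of a racemic 3-(arylmethyl)-2-oxobutanedioate. Dynamic kinetic resolution is meant to set both stereocentres in this one step.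
- The keto diester ⇐ ethyl dihydroferulate + diethyl oxalate (Claisen condensation).
- Rings: none is formed; both guaiacyl rings are bought.

Assumption: 1 is bought (it is also one Fischer esterification away from dihydroferulic acid), and the enantiomer of the triazolium salt in step 2 is chosen so that (2R,3R)-7 is formed; the two hands of the salt are equally available.

## Route

Step 1
Reactants: 1 ethyl 3-(4-hydroxy-3-methoxyphenyl)propanoate; 2 diethyl oxalate
Product: 4 diethyl 2-(4-hydroxy-3-methoxybenzyl)-3-oxobutanedioate (racemic keto-enol mixture), via disodium enolate-phenoxide salt 3 (not isolated)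
Conditions: NaOEt (2.3 equiv), 2 (1.5 equiv), EtOH/THF, 0 → 23 °C, 16 h; then cold 1 M HCl
Reagents that add atoms: none
Why: Crossed Claisen condensation: the ester enolate of 1 acylates the non-enolisable oxalate and the equilibrium is pulled over by deprotonation of the doubly activated product to salt 3 (the extra equivalent of base covers the phenol); the new stereocentre is left racemic on purpose because it must epimerise in step 2.

Step 2
Reactants: 4 diethyl 2-(4-hydroxy-3-methoxybenzyl)-3-oxobutanedioate; 5 4-(benzyloxy)-3-methoxybenzaldehyde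
Product: 7 diethyl (2R,3R)-2-[4-(benzyloxy)-3-methoxybenzoyl]-2-hydroxy-3-(4-hydroxy-3-methoxybenzyl)butanedioate, via Breslow intermediate 6 (not isolated)
Conditions: 5 (1.5 equiv), cis-2-(pentafluorophenyl)-5a,10b-dihydro-4H,6H-indeno[2,1-b][1,2,4]triazolo[4,3-d][1,4]oxazin-2-ium tetrafluoroborate (15 mol%) of the appropriate hand, i-Pr2NEt (30 mol%), 4 Å molecular sieves, t-BuOMe, 0 → 23 °C, Ar
Reagents that add atoms: none
Why: Proposed new method: the triazolylidene adds to 5 and proton transfer gives Breslow intermediate 6, whose now nucleophilic former aldehyde carbon attacks the ketone of 4 (far more electrophilic than 5 or either ester) before the catalyst is expelled, i.e. an NHC-catalysed cross-benzoin; 4 racemises through its achiral enol under the amine, so only its (R)-enantiomer is drained (dynamic kinetic resolution), with the acyl group arriving anti to the neighbouring ester (polar Felkin–Anh) on the ketone face chosen by the aminoindanol scaffold, which sets C2 and C3 together; the closest known reaction type is the carbene-catalysed dynamic kinetic asymmetric cross-benzoin of aldehydes with racemic β-halo α-keto esters.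

Step 3
Reactants: 7 diethyl (2R,3R)-2-[4-(benzyloxy)-3-methoxybenzoyl]-2-hydroxy-3-(4-hydroxy-3-methoxybenzyl)butanedioate
Product: 10 diethyl (2S,3R)-2-hydroxy-2,3-bis(4-hydroxy-3-methoxybenzyl)butanedioate, via debenzylated ketone 8 (not isolated), via benzylic alcohol 9 (not isolated)
Conditions: H2 (5 atm), Pd/C (10% palladium on carbon), EtOH–AcOH (4:1), 45 °C
Reagents that add atoms: none
Why: Catalytic hydrogenolysis: palladium cleaves the benzyl ether and reduces the electron-rich aryl ketone through benzylic alcohol 9 to CH2 (benzylic C–O cleavage helped by the para oxygen); no stereocentre is touched, and C2 is renamed R → S only because the CIP ranking of its substituents changes.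

Step 4
Reactants: 10 diethyl (2S,3R)-2-hydroxy-2,3-bis(4-hydroxy-3-methoxybenzyl)butanedioate
Product: 11 (−)-carinol, (2S,3S)-2,3-bis(4-hydroxy-3-methoxybenzyl)butane-1,2,4-triol
Conditions: LiAlH4 (6 equiv), THF, 0 → 65 °C, 4 h; then H2O, 1 M HCl to pH 3, EtOAc extraction
Reagents that add atoms: none
Why: Hydride reduction of both esters to primary alcohols with LiAlH4 (the excess covers the three acidic OH groups); the stereocentres are untouched, and C3 is renamed R → S by CIP ranking only.

## Compound list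

1 | ethyl 3-(4-hydroxy-3-methoxyphenyl)propanoate | CCOC(=O)CCc1ccc(O)c(OC)c1 | starting material
2 | diethyl oxalate | CCOC(=O)C(=O)OCC | starting material
3 | disodium enolate-phenoxide salt of 4 (not isolated) | [Na+].[Na+].CCOC(=O)C([O-])=C(Cc1ccc([O-])c(OC)c1)C(=O)OCC | intermediate
4 | diethyl 2-(4-hydroxy-3-methoxybenzyl)-3-oxobutanedioate (racemic) | CCOC(=O)C(=O)C(Cc1ccc(O)c(OC)c1)C(=O)OCC | intermediate
5 | 4-(benzyloxy)-3-methoxybenzaldehyde | COc1cc(C=O)ccc1OCc1ccccc1 | starting material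
6 | Breslow intermediate, enaminol of 5 on the enantiopure cis-fused triazolylidene, whose hand the SMILES omits (not isolated) | OC(c1ccc(OCc2ccccc2)c(OC)c1)=C1N(c2c(F)c(F)c(F)c(F)c2F)N=C2COC3Cc4ccccc4C3N12 | intermediate
7 | diethyl (2R,3R)-2-[4-(benzyloxy)-3-methoxybenzoyl]-2-hydroxy-3-(4-hydroxy-3-methoxybenzyl)butanedioate | COc1cc(C[C@@H](C(=O)OCC)[C@](O)(C(=O)OCC)C(=O)c2ccc(OCc3ccccc3)c(OC)c2)ccc1O | intermediate
8 | diethyl (2R,3R)-2-hydroxy-2-(4-hydroxy-3-methoxybenzoyl)-3-(4-hydroxy-3-methoxybenzyl)butanedioate (not isolated) | COc1cc(C[C@@H](C(=O)OCC)[C@](O)(C(=O)OCC)C(=O)c2ccc(O)c(OC)c2)ccc1O | intermediate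
9 | diethyl (2R,3R)-2-hydroxy-2-[hydroxy(4-hydroxy-3-methoxyphenyl)methyl]-3-(4-hydroxy-3-methoxybenzyl)butanedioate, both carbinol epimers (not isolated) | COc1cc(C[C@@H](C(=O)OCC)[C@](O)(C(=O)OCC)C(O)c2ccc(O)c(OC)c2)ccc1O | intermediate
10 | diethyl (2S,3R)-2-hydroxy-2,3-bis(4-hydroxy-3-methoxybenzyl)butanedioate | COc1cc(C[C@@H](C(=O)OCC)[C@](O)(C(=O)OCC)Cc2ccc(O)c(OC)c2)ccc1O | intermediate
11 | (−)-carinol, (2S,3S)-2,3-bis(4-hydroxy-3-methoxybenzyl)butane-1,2,4-triol | COc1cc(C[C@@H](CO)[C@](O)(CO)Cc2ccc(O)c(OC)c2)ccc1O | target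

## Count and risks

Total step count: 4. Longest linear sequence: 4 steps (1 → 4 → 7 → 10 → 11).

**Step 2 (most likely to fail).** The carbene may be throttled by the acidic, partly enolised keto diester, or the dynamic resolution may give poor dr or ee. The fallback replaces the carbene-catalysed addition by enolate alkylation with self-regeneration of the stereocentre. It sets out from 5 and rejoins the route at 11.
- Compound 5 is converted in one pot (LiBr, Me3SiCl, 1,1,3,3-tetramethyldisiloxane, MeCN) into 1-(benzyloxy)-4-(bromomethyl)-2-methoxybenzene F1.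
- Commercial diethyl (S)-malate is doubly deprotonated (LiN(SiMe3)2, THF, −78 → −20 °C) and alkylated anti with F1 to give diethyl (2S,3R)-3-[4-(benzyloxy)-3-methoxybenzyl]-2-hydroxybutanedioate F2.
- Saponification (KOH, aqueous dioxane, then HCl) gives (2S,3R)-3-[4-(benzyloxy)-3-methoxybenzyl]-2-hydroxybutanedioic acid F3.
- Pivalaldehyde with catalytic TsOH (pentane, water separator) closes the α-hydroxy acid to the cis-dioxolanone (2R)-3-[4-(benzyloxy)-3-methoxyphenyl]-2-[(2S,4S)-2-tert-butyl-5-oxo-1,3-dioxolan-4-yl]propanoic acid F4.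
- Its dianion (LiN(SiMe3)2, THF, −78 °C) takes a second portion of the bromide on the face away from the tert-butyl group, i.e. with retention at the carbinol carbon, to give (2R)-3-[4-(benzyloxy)-3-methoxyphenyl]-2-{(2S,4S)-4-[4-(benzyloxy)-3-methoxybenzyl]-2-tert-butyl-5-oxo-1,3-dioxolan-4-yl}propanoic acid F5.
- LiAlH4 (THF, reflux) reduces the acid and the dioxolanone to (2S,3S)-2,3-bis[4-(benzyloxy)-3-methoxybenzyl]butane-1,2,4-triol F6, and H2 over Pd/C (EtOAc/EtOH) removes both benzyl ethers to give 11.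

**Step 3.** The ketone of 7 sits next to a fully substituted carbon and may stop at the alcohol, or the acidic medium may trigger a pinacol-type shift of the intermediate diol. The fallback removes the benzylic oxygen through a lactone instead. It sets out from 7 and rejoins at 11, bypassing 10.
- NaBH4 (EtOH, 0 °C) reduces the ketone to diethyl (2R,3R)-2-{[4-(benzyloxy)-3-methoxyphenyl](hydroxy)methyl}-2-hydroxy-3-(4-hydroxy-3-methoxybenzyl)butanedioate F7.
- Catalytic TsOH (toluene, 60 °C) closes the new hydroxyl onto the C4 ester to the γ-lactone ethyl (3R,4R)-2-[4-(benzyloxy)-3-methoxyphenyl]-3-hydroxy-4-(4-hydroxy-3-methoxybenzyl)-5-oxooxolane-3-carboxylate F8.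
- H2 over Pd/C (EtOAc–AcOH) cleaves the activated benzylic lactone C–O bond together with the benzyl ether to give (2R,3S)-3-(ethoxycarbonyl)-3-hydroxy-2-(4-hydroxy-3-methoxybenzyl)-4-(4-hydroxy-3-methoxyphenyl)butanoic acid F9.
- LiAlH4 under the conditions of step 4 reduces acid and ester to 11.

**Step 1.** With a free phenol, the phenoxide may be acylated by the oxalate or the dianion may be too insoluble for a clean condensation. The fallback acylates a neutral silyl ketene acetal instead. It sets out from 1 and rejoins at 4.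
- LiN(i-Pr)2 (2.2 equiv) and Me3SiCl (THF, −78 °C) give the bis-silylated ketene acetal {[1-ethoxy-3-(3-methoxy-4-(trimethylsilyloxy)phenyl)prop-1-en-1-yl]oxy}trimethylsilane F10.
- C-acylation with ethyl chlorooxoacetate (CH2Cl2, −78 → 0 °C, 5 mol% ZnCl2) gives diethyl 2-[3-methoxy-4-(trimethylsilyloxy)benzyl]-3-oxobutanedioate F11.
- Dilute HCl in MeOH desilylates F11 to 4.

Further compounds
F1 | step 2 | 1-(benzyloxy)-4-(bromomethyl)-2-methoxybenzene | COc1cc(CBr)ccc1OCc1ccccc1
F2 | step 2 | diethyl (2S,3R)-3-[4-(benzyloxy)-3-methoxybenzyl]-2-hydroxybutanedioate | COc1cc(C[C@@H](C(=O)OCC)[C@H](O)C(=O)OCC)ccc1OCc1ccccc1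
F3 | step 2 | (2S,3R)-3-[4-(benzyloxy)-3-methoxybenzyl]-2-hydroxybutanedioic acid | COc1cc(C[C@@H](C(=O)O)[C@H](O)C(=O)O)ccc1OCc1ccccc1
F4 | step 2 | (2R)-3-[4-(benzyloxy)-3-methoxyphenyl]-2-[(2S,4S)-2-tert-butyl-5-oxo-1,3-dioxolan-4-yl]propanoic acid | COc1cc(C[C@@H](C(=O)O)[C@H](O2)C(=O)O[C@H]2C(C)(C)C)ccc1OCc1ccccc1
F5 | step 2 | (2R)-3-[4-(benzyloxy)-3-methoxyphenyl]-2-{(2S,4S)-4-[4-(benzyloxy)-3-methoxybenzyl]-2-tert-butyl-5-oxo-1,3-dioxolan-4-yl}propanoic acid | COc1cc(C[C@@H](C(=O)O)[C@](Cc3ccc(OCc4ccccc4)c(OC)c3)(O2)C(=O)O[C@H]2C(C)(C)C)ccc1OCc1ccccc1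
F6 | step 2 | (2S,3S)-2,3-bis[4-(benzyloxy)-3-methoxybenzyl]butane-1,2,4-triol | COc1cc(C[C@@H](CO)[C@](O)(CO)Cc2ccc(OCc3ccccc3)c(OC)c2)ccc1OCc1ccccc1
F7 | step 3 | diethyl (2R,3R)-2-{[4-(benzyloxy)-3-methoxyphenyl](hydroxy)methyl}-2-hydroxy-3-(4-hydroxy-3-methoxybenzyl)butanedioate | COc1cc(C[C@@H](C(=O)OCC)[C@](O)(C(=O)OCC)C(O)c2ccc(OCc3ccccc3)c(OC)c2)ccc1O
F8 | step 3 | ethyl (3R,4R)-2-[4-(benzyloxy)-3-methoxyphenyl]-3-hydroxy-4-(4-hydroxy-3-methoxybenzyl)-5-oxooxolane-3-carboxylate | COc1cc(C[C@H]2C(=O)OC(c3ccc(OCc4ccccc4)c(OC)c3)[C@@]2(O)C(=O)OCC)ccc1O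
F9 | step 3 | (2R,3S)-3-(ethoxycarbonyl)-3-hydroxy-2-(4-hydroxy-3-methoxybenzyl)-4-(4-hydroxy-3-methoxyphenyl)butanoic acid | COc1cc(C[C@@H](C(=O)O)[C@](O)(C(=O)OCC)Cc2ccc(O)c(OC)c2)ccc1O
F10 | step 1 | {[1-ethoxy-3-(3-methoxy-4-(trimethylsilyloxy)phenyl)prop-1-en-1-yl]oxy}trimethylsilane | CCOC(O[Si](C)(C)C)=CCc1ccc(O[Si](C)(C)C)c(OC)c1
F11 | step 1 | diethyl 2-[3-methoxy-4-(trimethylsilyloxy)benzyl]-3-oxobutanedioate | CCOC(=O)C(=O)C(Cc1ccc(O[Si](C)(C)C)c(OC)c1)C(=O)OCC
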